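A leftover comes with this recipe: at 0.800 equiv of reagent, 20.0% of the starting material finds no partner, so reagent is the limiting reagent and product stops at 80.0%. You asked for a quick number on these set-ups, and one quantity gives it.

| flask | starting material | reagent | free catalyst | remark | time |
|---|---|---|---|---|---|
| Sunday's | 0.50 M | 0.80 equiv | 0.5 mol% | run made earlier |  |
| Friday's | 0.25 M | 0.80 equiv | 0.5 mol% | run made earlier |  |
| Monday's | 0.38 M | 0.80 equiv | 0.5 mol% | run made earlier |  |
| Thursday's | 0.50 M | 0.80 equiv | 0.75 mol% | run made earlier |  |
| south | 0.50 M | 0.800 equiv | 0.5 mol% | everything together in a closed stirred flask, run for 5.0 h | 5.0 h |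
| west | 0.50 M (fed, over 5.00 h) | 0.800 equiv | 0.5 mol% | all but starting material at the start; starting material goes in evenly over 5.00 h, the run ends at 5.0 h | 5.0 h |
| east | 0.50 M | 0.800 equiv | 0.5 mol% | a single well-mixed tank run continuously and read at steady state, 5.0 h in it on average |  |
| north-west | 0.50 M | 0.800 equiv | 0.5 mol% | a single well-mixed tank run continuously and read at steady state, 25.0 h in it on average |  |

| run | time / h | product / % |
|---|---|---|
| Sunday's | 0.667 | 10.4 |
| Sunday's | 2.00 | 31.0 |
| Sunday's | 3.00 | 39.6 |
| Sunday's | 5.00 | 56.0 |
| Friday's | 0.500 | 2.5 |
| Friday's | 1.00 | 9.5 |
| Friday's | 2.50 | 18.7 |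
| Friday's | 6.00 | 37.8 |
| Monday's | 0.833 | 11.7 |
| Monday's | 2.00 | 21.7 |
| Monday's | 4.00 | 40.1 |
| Monday's | 6.00 | 52.8 |
| Thursday's | 0.500 | 12.4 |
| Thursday's | 1.00 | 22.6 |
| Thursday's | 2.50 | 46.4 |
| Thursday's | 6.00 | 71.3 |

(readings scatter by 1 percentage point)

- the set-up with the highest amount of product at the outlet or at the end, in percent of the starting material put in ("none" if the first two lie within 2 percentage points) (south / west / east / north-west / none)
- amount of product at the outlet or at the end, in percent of the starting material put in, south
- amount of product at the outlet or at the end, in percent of the starting material put in, west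
- amount of product at the outlet or at the end, in percent of the starting material put in, east
- amount of product at the outlet or at the end, in percent of the starting material put in, north-west

Let κ be the share of the remaining reagent consumed per hour, a pseudo-first-order constant. Product then equals κ times the mean reagent left times the time, so a curve can be replaced by its mean. Sunday's last reading gives κ = 0.241 h⁻¹. Dividing κ by the catalyst concentration gives the catalyst clock s = 1.61 L mol⁻¹ min⁻¹, which carries over to other charges. For Thursday's last reading, s gives 70.8% against 71.3% read. For Friday's, it gives 41.2%, more than the 37.8% read, and that gap exceeds the scatter, so thin starting material seems to cost some rate.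

South repeats Sunday's recipe, so 56.0% stands for it. A tank holds reagent at its outlet level instead of a falling mean, which gives 43.7% for east and 68.6% for north-west. West has to be bracketed. If starting material did not matter, west would match south; if each portion ran on its own, the stays would spread evenly from zero to 5.00 h, and averaging the curve over them gives 33.5%. The midpoint, 44.7%, is this reckoning's figure for west.

The forecast gave 56%, 50%, 44% and 69% for south, west, east and north-west, a west figure above this reckoning's, and chose north-west, adding of west that “this estimate is the most uncertain”.

The flask gives 55.7%, 41.9%, 43.9% and 67.1% in that order, so north-west leads.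

    starting material + free catalyst ⇌ catalyst intermediate A (K = 1.70 L mol⁻¹, k = 100 L mol⁻¹ min⁻¹)
    reagent + catalyst intermediate A → catalyst intermediate B (k = 7.00 L mol⁻¹ min⁻¹)
    catalyst intermediate B ⇌ catalyst intermediate C (K = 1.00, k = 2.60 min⁻¹)
    catalyst intermediate C ⇌ by-product + catalyst intermediate D (K = 45.0 M, k = 48.0 min⁻¹)
    catalyst intermediate D → free catalyst + product (k = 2.10 min⁻¹)

West falls below the midpoint. In south at 1.83 h, catalyst intermediate A falls back 32 times faster than it goes on. At 2.50 h, west holds 14.8% of its catalyst as catalyst intermediate A with 32.5% of the starting material free, less than south's 23.3% with 64.2% free. For the neighbour charged with 0.85 M, s gives 69.7%, and the computed flask gives 69.8%.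

The earlier runs and the new flask were generated by integration on assumed constants; noise was put on by code.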